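On the proposed steps, substrate that was lost stayed in the flask as intermediate, target or over-reaction product; the first step also makes by-product. I wrote this note for the flask below.

| setting | Friday's | Saturday's | Thursday's | flask |
|---|---|---|---|---|
| substrate | 0.034 M | 0.075 M | 0.050 M | 0.050 M |
| coupling partner | 0.075 M | 0.075 M | 0.11 M | 0.0750 M |
| remark | run made earlier | run made earlier | run made earlier |  |
| time |  |  |  | 12 min |

| run | time / min | intermediate / % | target / % | substrate / % |
|---|---|---|---|---|
| Friday's | 1.00 | 5.6 | 2.0 | 92.0 |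
| Friday's | 2.00 | 9.2 | 6.5 | 83.2 |
| Friday's | 3.00 | 10.1 | 12.6 | 78.4 |
| Friday's | 4.00 | 8.8 | 18.3 | 72.4 |
| Friday's | 5.00 | 9.3 | 22.3 | 66.6 |
| Friday's | 6.00 | 7.6 | 26.5 | 61.3 |
| Friday's | 8.00 | 5.8 | 32.3 | 53.4 |
| Saturday's | 0.500 | 3.1 | 0 | 95.5 |
| Saturday's | 0.833 | 5.6 | 1.1 | 93.1 |
| Saturday's | 1.33 | 6.8 | 3.0 | 89.1 |
| Saturday's | 2.00 | 8.1 | 6.8 | 85.2 |
| Saturday's | 3.00 | 9.6 | 11.8 | 78.8 |
| Saturday's | 5.00 | 7.2 | 21.5 | 69.0 |
| Saturday's | 8.00 | 5.3 | 30.3 | 58.7 |
| Thursday's | 0.500 | 5.7 | 1.5 | 93.7 |
| Thursday's | 1.00 | 7.7 | 3.3 | 88.3 |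
| Thursday's | 2.00 | 11.1 | 9.6 | 77.8 |
| Thursday's | 4.00 | 11.0 | 22.9 | 62.3 |
| Thursday's | 8.00 | 7.5 | 38.1 | 41.6 |

(each reading ± 0.5 percentage points)

- what may be going on: substrate + coupling partner -> intermediate + by-product; coupling partner + target -> over-reaction product; intermediate -> target

1. amount of intermediate in percent of the substrate charged, at 40 s, 3.0 min and 12 min

Thursday's run read the intermediate at 11.1% and 11.0% at 2.00 min and 4.00 min, so over that interval what left it matched, within the scatter, what the substrate lost. The level divided by that loss gave, as a reading, the relay time, the intermediate's lifetime, 1.43 min. The same interval gave a reading of 1.16 M⁻¹ min⁻¹ for the rate constant k of the first step.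

Since this time is shorter than 12 min, I took the late level in the flask as relay time × k × [substrate] × [coupling partner], in share of the charge (the steady-state approximation). I counted the partner as spent by the first step, used that level at 3.0 min and 12 min, and took 40 s as a rise toward the level at the charge:

40 s: 4.65%

3.0 min: 8.37%

12 min: 3.47%

The forecast said 4.5%, 10% and 3.7%. Its middle value, higher than mine, was the level “matching Friday and Saturday”.

The flask gave 4.61%, 8.97% and 3.95%.

    substrate + coupling partner → intermediate + by-product (k = 0.0200 M⁻¹ s⁻¹)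
    coupling partner + target → over-reaction product (k = 0.0150 M⁻¹ s⁻¹)
    intermediate → target (k = 0.0110 s⁻¹)

At 4.00 min the flask made intermediate at 0.914 of the rate at which it used it up. Saturday's run, put through the same relay-time line at 8.00 min, gave 4.29%, and the reading there was 5.3%.

The runs stem from a simulated flask for an exercise; noise was put on by code.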